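(The data were generated by integration from invented constants; noise was put on by code.)

The constants of this flask fold into one concentration, so here is your quick number on that footing. Take the level of starting material at which the route to target and the loss consume it equally fast, a crossover for the selectivity. This is my own reckoning from the runs below.

| flask | starting material | catalyst | time |
|---|---|---|---|
| amber | 0.500 M | 0.00100 M |  |
| teal | 0.200 M | 0.00100 M |  |
| green | 1.00 M | 0.00100 M |  |
| ochre | 0.500 M | 0.00150 M |  |
| red | 0.500 M | 0.00100 M | 1300 h |

| run | time / h | [target] / M |
|---|---|---|
| amber run | 7.9 | 0.046 |
| amber run | 24 | 0.123 |
| amber run | 46 | 0.191 |
| amber run | 73 | 0.233 |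
| amber run | 100 | 0.281 |
| amber run | 140 | 0.278 |
| amber run | 180 | 0.309 |
| amber run | 220 | 0.306 |
| teal run | 7.9 | 0.025 |
| teal run | 24 | 0.054 |
| teal run | 46 | 0.097 |
| teal run | 73 | 0.119 |
| teal run | 100 | 0.142 |
| teal run | 140 | 0.149 |
| teal run | 180 | 0.152 |
| teal run | 220 | 0.162 |
| green run | 7.9 | 0.073 |
| green run | 24 | 0.178 |
| green run | 46 | 0.280 |
| green run | 73 | 0.348 |
| green run | 100 | 0.392 |
| green run | 140 | 0.433 |
| green run | 180 | 0.454 |
| green run | 220 | 0.458 |
| ochre run | 7.9 | 0.094 |
| ochre run | 24 | 0.234 |
| ochre run | 46 | 0.326 |
| ochre run | 73 | 0.367 |
| ochre run | 100 | 0.389 |
| ochre run | 140 | 0.403 |
| ochre run | 180 | 0.404 |
| ochre run | 220 | 0.387 |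

(standard deviation of a reading: 0.005 M)

- Overall: starting material -> target, with catalyst as catalyst.
- Constant volume, constant temperature.
- Readings of a species count what is bound in complexes too.
- An order is taken over about fifteen percent of the charge, up and down.

- apparent order in [catalyst] of the starting rate, round the charge of the amber run (the rate where two percent of its starting material have turned into target)
- apparent order in [starting material] of the starting rate, round the charge of the amber run (the rate where two percent of its starting material have turned into target) (one fixed amount of target, the same in the runs compared)
- target in the red run at 1300 h, as a share of the starting material charged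
- which of these the readings show (the catalyst dies by itself / the catalyst rests as a dimer / two substrates go astray together / the product binds the substrate / the catalyst wakes slowly / nothing beyond the main steps)

At the last reading, target stands at 81.0% of the charge in the teal run, 61.2% in the amber run and 45.8% in the green run, so the share is smaller in the green run than in the teal run. I read that as a loss of higher order in starting material than the route to target, and I take them as second and first order. The odds of target against loss at any moment are then the crossover over the current level. As a rough step, I put the level over a whole run at half the charge.

Taking the last reading of the green run as its stall, 0.458 M of target against 0.542 M of the rest gives odds of 0.845. Multiplying by half the green charge gives 0.423 M, the crossover concentration at the catalyst charge of the green run. The red run has a charge of 0.500 M and the catalyst of the green run, so the crossover divided by itself plus half that charge gives 62.8%, and that is my number.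

Your forecast gives 1.7 for the apparent order in catalyst of the starting rate, 0.65 for the apparent order in starting material of that rate and 62% for the red run, and its assignment reads: two substrates go astray together. Its ground for the red run is “Same charge as amber, already finished”. I take your orders and your assignment as they stand. On the red run we differ by 0.80 percentage points, mine coming from the green run and yours from the amber run.

    catalyst + starting material ⇌ catalyst-substrate complex, settled at all times (0.2970 M⁻¹)
    catalyst-substrate complex + catalyst → target + 2 catalyst (56880 M⁻¹ h⁻¹)
    2 starting material → homo dimer (0.01868 M⁻¹ h⁻¹)

The flask gives 64.1% of the charge in the red run at 1300 h, 1.3 points above the share from the crossover, and the assignment reads: two substrates go astray together. The apparent orders of the starting rate round the amber charge come out at 2.0 in catalyst and 0.76 in starting material. Scaling the crossover by the catalyst ratio raised to that catalyst order gives 0.968 M for the ochre run, and so, with the level again put at half the charge, a share of 79.5% of its charge. The last 3 readings of the ochre run average 79.6% of its charge.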